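**Strategy.** Everything rests on the disconnection between the ketone carbon and ring carbon C1 of the cyclohexene. The key step exploits the free C6 hydroxyl that sits ortho to the C7 acyl group on the benzofuran. This salicyl unit steers rhodium into the formyl C–H bond of a furan-fused salicylaldehyde, so that phenylacetylene is hydroacylated and the carbonyl–C1 bond forms as an (E)-enone. In the same flask the hydroxyl and the new ketone chelate a chiral borate, and (E)-β-ocimene closes the cyclohexene ring (C1 to C6) by an endo Diels–Alder reaction that sets C1, C2 and C6. Three components are joined in one operation; the precursor is 6-hydroxy-4-methoxybenzofuran-7-carbaldehyde.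

Key step: step 3

Locants used: benzofuran O1, C2, C3, C3a, C4 (OMe), C5, C6 (OH), C7 (acyl), C7a; cyclohexene C1 (aroyl), C2 (prenyl), C3 (methyl), C4, C5, C6 (phenyl).

The route is written for the enantiomer of VANOL that leaves open the enone face leading to the (1R,2S,6R) series; the facial sense of the first run shows which one this is.

Step 1
Reactants: 1 2,6-dihydroxy-4-methoxybenzaldehyde
Product: 2 2,6-dihydroxy-3-iodo-4-methoxybenzaldehyde
Conditions: NIS (1.0 equiv), TFA (cat.), MeCN, 0 °C to rt
Reagents that add atoms: N-iodosuccinimide, O=C1CCC(=O)N1I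
Why: Electrophilic aromatic iodination takes place at the ring carbon flanked by the C2 hydroxyl and the C4 methoxyl, the two open positions being equivalent by symmetry, so that a single mono-iodide should result when one equivalent of NIS is used.

Step 2
Reactants: 2 2,6-dihydroxy-3-iodo-4-methoxybenzaldehyde, 3 ethynyltrimethylsilane
Product: 6 6-hydroxy-4-methoxy-1-benzofuran-7-carbaldehyde, via silylalkynyl phenol 4 (not isolated), via ethynyl phenol 5 (not isolated)
Conditions: PdCl2(PPh3)2 (3 mol%), CuI (5 mol%), Et3N, THF, 45 °C; then TBAF (4 equiv), 65 °C; aq. NH4Cl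
Reagents that add atoms: none
Why: Sonogashira coupling at the aryl iodide is followed in the same flask by fluoride-induced C–Si cleavage and 5-endo-dig hydroalkoxylation of the alkyne by the only adjacent phenoxide (the copper still present assists), which closes the furan ring at its O1–C2 bond without creating a stereocentre.

Step 3
Reactants: 6 6-hydroxy-4-methoxy-1-benzofuran-7-carbaldehyde, 7 phenylacetylene, 8 (E)-β-ocimene
Product: 10 (6-hydroxy-4-methoxy-1-benzofuran-7-yl)[(1R,2S,6R)-3-methyl-2-(3-methylbut-2-en-1-yl)-6-phenylcyclohex-3-en-1-yl]methanone, via hydroxychalcone 9 (not isolated)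
Conditions: (a) [RhCl(cod)]2 (2.5 mol%), dppf (5 mol%), Na2CO3 (10 mol%), 7 (1.2 equiv, slow addition), toluene, 100 °C; (b) cooled, cannula-filtered onto pre-formed VANOL/B(OPh)3 borate (1.3 equiv, from whichever VANOL enantiomer delivers (1R,2S,6R)-10), 8 (3 equiv), 4 Å MS, PhCF3, rt; aq. NaHCO3; VANOL recovered
Reagents that add atoms: none
Why: The sodium phenoxide of 6 binds Rh(I) and directs oxidative addition into the adjacent formyl C–H bond; the five-membered acyl rhodium hydride chelate resists decarbonylation, adds syn across 7 with rhodium at the unsubstituted alkyne carbon, and reductive elimination forms the carbonyl–Cα bond of (E)-enone 9 (closest known type: rhodium-catalysed alkyne hydroacylation by salicylaldehydes). The same C6 hydroxyl and the ketone oxygen of 9 then displace phenoxide from the chiral borate to give a four-coordinate O,O-chelate that lowers the enone LUMO (closest known type: chiral boron-mediated Diels–Alder reaction of 2'-hydroxychalcones). The cyclohexene ring closes by an intermolecular endo [4+2] cycloaddition of the s-cis diene of 8, in which C1–C2 and C5–C6 form in one suprafacial event, the unsubstituted CH2 terminus of the diene bonding to the β-carbon that becomes C6. C1 and C6 should be trans because the (E)-enone geometry is retained, C1 and C2 cis because the chelated aroyl group sits endo to the (E)-configured diene terminus, and the absolute configuration (1R,2S,6R) should follow from the enone face left open by the biaryl diol on boron. The step needs linear regioselectivity in the alkyne insertion, secured by the steric bias of the phenyl group and the rigid chelate, and chemoselectivity for the enone over the prenyl and furan π-bonds, secured by boron activation of the enone alone; any (Z)-diene cannot easily reach the s-cis form and stays behind.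

**Compound list**

1 | 2,6-dihydroxy-4-methoxybenzaldehyde | COc1cc(O)c(C=O)c(O)c1 | starting material
2 | 2,6-dihydroxy-3-iodo-4-methoxybenzaldehyde | COc1cc(O)c(C=O)c(O)c1I | intermediate
3 | ethynyltrimethylsilane | C#C[Si](C)(C)C | starting material
4 | 2,6-dihydroxy-4-methoxy-3-[(trimethylsilyl)ethynyl]benzaldehyde | COc1cc(O)c(C=O)c(O)c1C#C[Si](C)(C)C | intermediate
5 | 3-ethynyl-2,6-dihydroxy-4-methoxybenzaldehyde | COc1cc(O)c(C=O)c(O)c1C#C | intermediate
6 | 6-hydroxy-4-methoxy-1-benzofuran-7-carbaldehyde | COc1cc(O)c(C=O)c2occc12 | intermediate
7 | phenylacetylene | C#Cc1ccccc1 | starting material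
8 | (E)-β-ocimene, (3E)-3,7-dimethylocta-1,3,6-triene | C=C/C(C)=C/CC=C(C)C | starting material
9 | (E)-1-(6-hydroxy-4-methoxy-1-benzofuran-7-yl)-3-phenylprop-2-en-1-one | COc1cc(O)c(C(=O)/C=C/c2ccccc2)c2occc12 | intermediate
10 | (6-hydroxy-4-methoxy-1-benzofuran-7-yl)[(1R,2S,6R)-3-methyl-2-(3-methylbut-2-en-1-yl)-6-phenylcyclohex-3-en-1-yl]methanone | COc1cc(O)c(C(=O)[C@@H]2[C@H](CC=C(C)C)C(C)=CC[C@H]2c2ccccc2)c2occc12 | target

**Step count.** Total: 3 steps. Longest linear sequence: 3 steps (1 → 2 → 6 → 10).

**Steps most likely to fail**

Step 3. The alkyne may insert with the opposite regiochemistry or oligomerise on rhodium, the acyl rhodium hydride may decarbonylate, and carried-over metal or base may erode the facial selectivity of the cycloaddition. The fallback sets out from 6 and forms the same carbonyl–Cα bond by carbonyl addition. The phenol is capped (MOMCl, i-Pr2NEt, CH2Cl2) to give 4-methoxy-6-(methoxymethoxy)-1-benzofuran-7-carbaldehyde F1. (E)-Styrylmagnesium bromide (THF, 0 °C) should then add to the formyl group to give the racemic allylic alcohol (E)-1-[4-methoxy-6-(methoxymethoxy)-1-benzofuran-7-yl]-3-phenylprop-2-en-1-ol F2. MnO2 (CH2Cl2, rt) should oxidise it to (E)-1-[4-methoxy-6-(methoxymethoxy)-1-benzofuran-7-yl]-3-phenylprop-2-en-1-one F3. HCl in MeOH removes the acetal, and the route is rejoined at 9, which is then isolated and taken through stage (b) of step 3 as a separate operation to 10.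

Step 2. The alkyne may homocouple, or the 5-endo cyclisation of the hydrogen-bonded phenoxide may stall. The fallback sets out from 2. Suzuki–Miyaura coupling with (E)-2-(2-ethoxyethenyl)-4,4,5,5-tetramethyl-1,3,2-dioxaborolane (Pd(dppf)Cl2, K2CO3, dioxane/H2O, 80 °C) should give the enol ether 3-[(E)-2-ethoxyethenyl]-2,6-dihydroxy-4-methoxybenzaldehyde F4. TsOH in THF should then close the furan by attack of the C2 hydroxyl on the derived oxocarbenium ion and loss of ethanol, coming back to the route at 6.

Step 1. Di-iodination or oxidative degradation of the electron-rich ring may occur. The fallback sets out from 1 and avoids the halide altogether. Mono-O-alkylation with bromoacetaldehyde diethyl acetal (K2CO3, DMF, 90 °C) should give 2-(2,2-diethoxyethoxy)-6-hydroxy-4-methoxybenzaldehyde F5. Amberlyst-15 in chlorobenzene at 120 °C should then cyclise the derived oxocarbenium ion onto the free ring carbon ortho to the ether oxygen with loss of two molecules of ethanol, coming back to the route at 6 and bypassing 2.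

**Further compounds**

F1 | step 3 | 4-methoxy-6-(methoxymethoxy)-1-benzofuran-7-carbaldehyde | COCOc1cc(OC)c2ccoc2c1C=O
F2 | step 3 | (E)-1-[4-methoxy-6-(methoxymethoxy)-1-benzofuran-7-yl]-3-phenylprop-2-en-1-ol (racemic) | COCOc1cc(OC)c2ccoc2c1C(O)/C=C/c1ccccc1
F3 | step 3 | (E)-1-[4-methoxy-6-(methoxymethoxy)-1-benzofuran-7-yl]-3-phenylprop-2-en-1-one | COCOc1cc(OC)c2ccoc2c1C(=O)/C=C/c1ccccc1
F4 | step 2 | 3-[(E)-2-ethoxyethenyl]-2,6-dihydroxy-4-methoxybenzaldehyde | CCO/C=C/c1c(OC)cc(O)c(C=O)c1O
F5 | step 1 | 2-(2,2-diethoxyethoxy)-6-hydroxy-4-methoxybenzaldehyde | CCOC(COc1cc(OC)cc(O)c1C=O)OCC
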